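Ring B (the acetyl-bearing cyclohexadienone) is traced back to achiral 2-geranyl-2-methylcyclohexane-1,3-dione; ring A arrives late as geranylated butyrylphloroglucinol through a one-carbon Mannich link. The route exploits the fact that the quaternary carbon of ring B (C-methyl, C-geranyl) sits between two oxygen-bearing ring carbons: in the saturated dione these are two enantiotopic C=O groups at C1 and C3 flanking C2. One catalytic transfer hydrogenation reduces a single carbonyl, which turns C2 into a fixed stereocentre without forming any skeletal bond. The carbinol then keeps the two sides of the ring distinct while the third ring oxygen and the acetyl group are installed, and is oxidised back just before the bridge is made.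

Key step: step 2

Assumption: for this dione class the (R,R)-configured ruthenium complex is taken to be the antipode that gives the (3R)-carbinol; if a trial shows the opposite sense, the (S,S)-complex replaces it with nothing else changed.

Abbreviations: geranyl = (2E)-3,7-dimethylocta-2,6-dien-1-yl; TBS = tert-butyldimethylsilyl.

Step 1
Reactants: 1 2-methylcyclohexane-1,3-dione; 2 geranyl bromide
Product: 3 2-geranyl-2-methylcyclohexane-1,3-dione (achiral)
Conditions: NaOH (1 M aq.), rt
Reagents that add atoms: none
Why: Enolate C-alkylation by SN2 at the primary allylic bromide, run in water so that hydrogen bonding to the enolate oxygens steers the soft electrophile to carbon, should give the 2,2-disubstituted dione with the E-alkene of 2 untouched.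

Step 2
Reactants: 3 2-geranyl-2-methylcyclohexane-1,3-dione
Product: 4 (2R,3R)-2-geranyl-3-hydroxy-2-methylcyclohexan-1-one (OH cis to geranyl)
Conditions: RuCl(p-cymene)[(R,R)-TsDPEN] (1 mol%), HCO2H/Et3N (5:2), CH2Cl2, 25 °C
Reagents that add atoms: none
Why: This is a Noyori–Ikariya asymmetric transfer hydrogenation: the divalent ruthenium amide takes H2 from formic acid (CO2 is lost) and the Ru–H/N–H pair passes hydride and proton to one C=O through a six-membered outer-sphere transition state without a substrate–metal bond. The closest known reaction type is the desymmetrising mono-reduction of 2-alkyl-2-methylcycloalkane-1,3-diones by the same catalyst family; no ring is closed and no skeletal bond is formed. The carbinol carbon C3 is set by the chiral diamine ligand (catalyst control of the carbonyl face), and C2 becomes stereogenic because, for that face, hydride should arrive anti to the bulky geranyl chain, which singles out one of the two carbonyls, places OH cis to geranyl and gives (2R,3R). The step needs choice of one enantiotopic carbonyl, a stop at mono-reduction and inert alkenes: these are secured by the size difference between CH3 and the geranyl branch at C2, by the lower reactivity of the hindered β-hydroxy ketone, and by polar hydride transfer that does not touch unactivated trisubstituted C=C bonds. Any trans diastereomer (OH cis to methyl) is removed by chromatography here, because after the later re-oxidation it would surface as the enantiomer.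

Step 3
Reactants: 4 (2R,3R)-2-geranyl-3-hydroxy-2-methylcyclohexan-1-one
Product: 5 (2R,3R)-3-(TBS-oxy)-2-geranyl-2-methylcyclohexan-1-one
Conditions: TBSCl, imidazole, DMF, 40 °C
Reagents that add atoms: tert-butyldimethylsilyl chloride, CC(C)(C)[Si](C)(C)Cl
Why: Imidazole-mediated silylation of the secondary alcohol should mask the carbinol for the basic, oxidative and acylating steps ahead without touching either stereocentre or the ketone.

Step 4
Reactants: 5 (2R,3R)-3-(TBS-oxy)-2-geranyl-2-methylcyclohexan-1-one
Product: 6 (5R,6R)-5-(TBS-oxy)-6-geranyl-6-methylcyclohex-2-en-1-one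
Conditions: LiN(iPr)2, THF, −78 °C; then PhS(Cl)=N-t-Bu, −78 °C
Reagents that add atoms: none
Why: In this Mukaiyama dehydrogenation the lithium enolate, which can form only toward C6 because C2 is quaternary, attacks sulfur of the sulfinimidoyl chloride and the adduct undergoes syn-elimination at low temperature, so the enone should form without any electrophilic metal near the geranyl alkenes.

Step 5
Reactants: 6 (5R,6R)-5-(TBS-oxy)-6-geranyl-6-methylcyclohex-2-en-1-one
Product: 7 (3R,4R)-4-(TBS-oxy)-3-geranyl-3-methyl-7-oxabicyclo[4.1.0]heptan-2-one (epoxide carbons unassigned)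
Conditions: H2O2 (30% aq.), NaOH (cat.), MeOH, 0 °C
Reagents that add atoms: hydrogen peroxide, OO
Why: In a Weitz–Scheffer nucleophilic epoxidation hydroperoxide adds only to the electron-poor enone C=C and leaves the electron-rich geranyl alkenes alone, and the new epoxide stereocentres need no control because step 6 erases both.

Step 6
Reactants: 7 (3R,4R)-4-(TBS-oxy)-3-geranyl-3-methyl-7-oxabicyclo[4.1.0]heptan-2-one
Product: 8 (4R,5R)-5-(TBS-oxy)-4-geranyl-4-methylcyclohexane-1,3-dione
Conditions: Pd(PPh3)4 (5 mol%), dppe (5 mol%), toluene, 80 °C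
Reagents that add atoms: none
Why: In the palladium-catalysed isomerisation of an α,β-epoxy ketone to a β-diketone, zerovalent palladium opens the Cα–O bond, the palladium alkoxide loses its carbinol hydrogen by β-hydride elimination and C–H reductive elimination closes the cycle, all under neutral conditions that should spare the silyl ether and the alkenes.

Step 7
Reactants: 8 (4R,5R)-5-(TBS-oxy)-4-geranyl-4-methylcyclohexane-1,3-dione
Product: 10 (5R,6R)-2-acetyl-5-(TBS-oxy)-6-geranyl-3-hydroxy-6-methylcyclohex-2-en-1-one (enol form of the 2-acetyl-1,3-dione), via enol acetate 9 (not isolated)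
Conditions: AcOH, DCC, DMAP, CH2Cl2, rt
Reagents that add atoms: acetic acid, CC(=O)O
Why: Carbodiimide esterification gives the enol ester, and 4-dimethylaminopyridine then moves the acyl group from oxygen to carbon (O-to-C acyl transfer of cyclic 1,3-dione enol esters), which should place acetyl on the only carbon flanked by both carbonyls while the carbinol still holds the stereochemical information.

Step 8
Reactants: 10 (5R,6R)-2-acetyl-5-(TBS-oxy)-6-geranyl-3-hydroxy-6-methylcyclohex-2-en-1-one
Product: 11 (5R,6R)-2-acetyl-6-geranyl-3,5-dihydroxy-6-methylcyclohex-2-en-1-one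
Conditions: HF·pyridine, THF, 0 °C to rt
Reagents that add atoms: none
Why: Fluoride-driven desilylation in a mildly acidic medium keeps the triketone protonated, so the β-hydroxy ketone should not be pushed toward E1cB dehydration, and the geranyl alkenes tolerate buffered HF at this temperature.

Step 9
Reactants: 11 (5R,6R)-2-acetyl-6-geranyl-3,5-dihydroxy-6-methylcyclohex-2-en-1-one
Product: 12 (4R)-2-acetyl-4-geranyl-3,5-dihydroxy-4-methylcyclohexa-2,5-dien-1-one (ring-B trione in its dienol form)
Conditions: Dess–Martin periodinane, CH2Cl2, 0 °C to rt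
Reagents that add atoms: none
Why: Dess–Martin oxidation of the secondary alcohol under neutral, non-aqueous conditions should give the trione, which stays chiral only because the acetyl group already marks one side of the ring, so acyl-transfer catalysts are kept away from 12 (an acetyl shift to the free ring carbon would give the enantiomer).

Step 10
Reactants: 13 1-(2,4,6-trihydroxyphenyl)butan-1-one; 2 geranyl bromide
Product: 14 1-(3-geranyl-2,4,6-trihydroxyphenyl)butan-1-one
Conditions: DBU, THF, 0 °C to rt
Reagents that add atoms: none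
Why: Base-mediated C-alkylation of the phloroglucinol phenolate (SN2 at the allylic bromide through ring carbon) should give one regioisomer because the two free ring positions of 13 are equivalent, with a slight deficit of 2 limiting double alkylation.

Step 11
Reactants: 12 (4R)-2-acetyl-4-geranyl-3,5-dihydroxy-4-methylcyclohexa-2,5-dien-1-one; 14 1-(3-geranyl-2,4,6-trihydroxyphenyl)butan-1-one
Product: 17 target 1-[3-{[(3R)-5-acetyl-3-geranyl-2,4-dihydroxy-3-methyl-6-oxocyclohexa-1,4-dien-1-yl]methyl}-5-geranyl-2,4,6-trihydroxyphenyl]butan-1-one, via Mannich base 15 (not isolated), via methylene trione 16 (not isolated)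
Conditions: Me2N=CH2+ I−, Et3N, CH2Cl2, 0 °C to rt; then 14, MeCN, 60 °C
Reagents that add atoms: N,N-dimethylmethyleneiminium iodide (Eschenmoser's salt), C=[N+](C)C.[I-]
Why: A Mannich reaction at the free, doubly activated ring carbon of 12, E1cB loss of dimethylamine to the quinone-methide-like methylene trione and conjugate addition of the only free aromatic carbon of 14 with re-aromatisation (Mannich-base alkylation) should join rings A and B through CH2 under near-neutral conditions that neither involve the quaternary stereocentre nor exchange the bridge.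

Compound list
1 | 2-methylcyclohexane-1,3-dione | CC1C(=O)CCCC1=O | starting material
2 | geranyl bromide, (2E)-1-bromo-3,7-dimethylocta-2,6-diene | BrC/C=C(\C)CCC=C(C)C | starting material
3 | 2-geranyl-2-methylcyclohexane-1,3-dione (achiral; C1 and C3 carbonyls enantiotopic) | O=C1CCCC(=O)C1(C)C/C=C(\C)CCC=C(C)C | intermediate
4 | (2R,3R)-2-geranyl-3-hydroxy-2-methylcyclohexan-1-one (OH cis to geranyl) | C1[C@@H](O)[C@@](C)(C/C=C(\C)CCC=C(C)C)C(=O)CC1 | intermediate
5 | (2R,3R)-3-(TBS-oxy)-2-geranyl-2-methylcyclohexan-1-one | C1[C@@H](O[Si](C)(C)C(C)(C)C)[C@@](C)(C/C=C(\C)CCC=C(C)C)C(=O)CC1 | intermediate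
6 | (5R,6R)-5-(TBS-oxy)-6-geranyl-6-methylcyclohex-2-en-1-one | C1[C@@H](O[Si](C)(C)C(C)(C)C)[C@@](C)(C/C=C(\C)CCC=C(C)C)C(=O)C=C1 | intermediate
7 | (3R,4R)-4-(TBS-oxy)-3-geranyl-3-methyl-7-oxabicyclo[4.1.0]heptan-2-one (epoxide carbons unassigned; either diastereomer serves) | C1[C@@H](O[Si](C)(C)C(C)(C)C)[C@@](C)(C/C=C(\C)CCC=C(C)C)C(=O)C2OC12 | intermediate
8 | (4R,5R)-5-(TBS-oxy)-4-geranyl-4-methylcyclohexane-1,3-dione | C1[C@@H](O[Si](C)(C)C(C)(C)C)[C@@](C)(C/C=C(\C)CCC=C(C)C)C(=O)CC1=O | intermediate
9 | (4R,5R)-5-(TBS-oxy)-4-geranyl-4-methyl-3-oxocyclohex-1-en-1-yl acetate (not isolated; less hindered regioisomer drawn, the other rearranges to the same product) | C1[C@@H](O[Si](C)(C)C(C)(C)C)[C@@](C)(C/C=C(\C)CCC=C(C)C)C(=O)C=C1OC(C)=O | intermediate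
10 | (5R,6R)-2-acetyl-5-(TBS-oxy)-6-geranyl-3-hydroxy-6-methylcyclohex-2-en-1-one | C1[C@@H](O[Si](C)(C)C(C)(C)C)[C@@](C)(C/C=C(\C)CCC=C(C)C)C(=O)C(C(C)=O)=C1O | intermediate
11 | (5R,6R)-2-acetyl-6-geranyl-3,5-dihydroxy-6-methylcyclohex-2-en-1-one | C1[C@@H](O)[C@@](C)(C/C=C(\C)CCC=C(C)C)C(=O)C(C(C)=O)=C1O | intermediate
12 | (4R)-2-acetyl-4-geranyl-3,5-dihydroxy-4-methylcyclohexa-2,5-dien-1-one | C1=C(O)[C@@](C)(C/C=C(\C)CCC=C(C)C)C(O)=C(C(C)=O)C1=O | intermediate
13 | 1-(2,4,6-trihydroxyphenyl)butan-1-one | CCCC(=O)c1c(O)cc(O)cc1O | starting material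
14 | 1-(3-geranyl-2,4,6-trihydroxyphenyl)butan-1-one | CCCC(=O)c1c(O)cc(O)c(C/C=C(\C)CCC=C(C)C)c1O | intermediate
15 | (4R)-2-acetyl-6-[(dimethylamino)methyl]-4-geranyl-3,5-dihydroxy-4-methylcyclohexa-2,5-dien-1-one (not isolated) | CN(C)CC1=C(O)[C@@](C)(C/C=C(\C)CCC=C(C)C)C(O)=C(C(C)=O)C1=O | intermediate
16 | (4S)-2-acetyl-4-geranyl-3-hydroxy-4-methyl-6-methylidenecyclohex-2-ene-1,5-dione (not isolated; same spatial arrangement as 12, the descriptor changes through ranking only) | C=C1C(=O)[C@@](C)(C/C=C(\C)CCC=C(C)C)C(O)=C(C(C)=O)C1=O | intermediate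
17 | 1-[3-{[(3R)-5-acetyl-3-geranyl-2,4-dihydroxy-3-methyl-6-oxocyclohexa-1,4-dien-1-yl]methyl}-5-geranyl-2,4,6-trihydroxyphenyl]butan-1-one | CCCC(=O)c1c(O)c(C/C=C(\C)CCC=C(C)C)c(O)c(CC2=C(O)[C@@](C)(C/C=C(\C)CCC=C(C)C)C(O)=C(C(C)=O)C2=O)c1O | target

Total step count: 11. Longest linear sequence: 10 (steps 1 to 9, then step 11); step 10 is a one-step side branch.

Steps most likely to fail

Step 2. The risk is incomplete discrimination between the two enantiotopic carbonyls: hydride delivered partly syn to geranyl or to the other carbonyl face would erode the enantiomeric purity of everything downstream, and over-reduction to the diol is possible. The fallback replaces desymmetrisation by resolution. Setting out from 3, NaBH4 (0.3 equiv) in MeOH at −78 °C should give racemic cis-2-geranyl-3-hydroxy-2-methylcyclohexan-1-one F1. Esterification with (S)-O-methylmandelic acid (DCC, DMAP, CH2Cl2) should give two diastereomeric esters, (1R,2R)-2-geranyl-2-methyl-3-oxocyclohexyl (2S)-methoxy(phenyl)acetate F2 and (1S,2S)-2-geranyl-2-methyl-3-oxocyclohexyl (2S)-methoxy(phenyl)acetate F3, to be separated by chromatography. K2CO3 in MeOH then cleaves F2, and the route is rejoined at 4.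

Step 11. The risk is that self-condensation of the methylene trione, or exchange of the methylene bridge between like partners, outpaces the cross-coupling. The fallback places the electrophile on ring A instead of ring B. Setting out from 14, Me2N=CH2+ I− and Et3N in CH2Cl2 should give the Mannich base 1-{3-[(dimethylamino)methyl]-5-geranyl-2,4,6-trihydroxyphenyl}butan-1-one F5. Warmed with 12 in MeCN, it should lose dimethylamine to the ortho-quinone methide 2-butanoyl-4-geranyl-3,5-dihydroxy-6-methylidenecyclohexa-2,4-dien-1-one F6, which is captured by the free enol carbon of 12. The route is rejoined at 17.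

Step 6. The risk is that the epoxide opens sluggishly at the hindered ring, or that the palladium alkoxide diverts to elimination or 1,2-dione formation instead of β-hydride elimination. The fallback reduces and then oxidises. Setting out from 7, SmI2 in THF/MeOH at −90 °C should cleave the Cα–O bond to give (2R,3R)-3-(TBS-oxy)-2-geranyl-5-hydroxy-2-methylcyclohexan-1-one F4 (C5 epimers, both usable). Dess–Martin oxidation of F4 in CH2Cl2 rejoins the route at 8.

Further compounds
F1 | step 2 | racemic cis-2-geranyl-3-hydroxy-2-methylcyclohexan-1-one (both enantiomers) | C1[C@@H](O)[C@@](C)(C/C=C(\C)CCC=C(C)C)C(=O)CC1.C1[C@H](O)[C@](C)(C/C=C(\C)CCC=C(C)C)C(=O)CC1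
F2 | step 2 | (1R,2R)-2-geranyl-2-methyl-3-oxocyclohexyl (2S)-methoxy(phenyl)acetate | C1[C@@H](OC(=O)[C@@H](OC)c2ccccc2)[C@@](C)(C/C=C(\C)CCC=C(C)C)C(=O)CC1
F3 | step 2 | (1S,2S)-2-geranyl-2-methyl-3-oxocyclohexyl (2S)-methoxy(phenyl)acetate | C1[C@H](OC(=O)[C@@H](OC)c2ccccc2)[C@](C)(C/C=C(\C)CCC=C(C)C)C(=O)CC1
F4 | step 6 | (2R,3R)-3-(TBS-oxy)-2-geranyl-5-hydroxy-2-methylcyclohexan-1-one (C5 unassigned) | C1[C@@H](O[Si](C)(C)C(C)(C)C)[C@@](C)(C/C=C(\C)CCC=C(C)C)C(=O)CC1O
F5 | step 11 | 1-{3-[(dimethylamino)methyl]-5-geranyl-2,4,6-trihydroxyphenyl}butan-1-one | CCCC(=O)c1c(O)c(C/C=C(\C)CCC=C(C)C)c(O)c(CN(C)C)c1O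
F6 | step 11 | 2-butanoyl-4-geranyl-3,5-dihydroxy-6-methylidenecyclohexa-2,4-dien-1-one | CCCC(=O)C1=C(O)C(C/C=C(\C)CCC=C(C)C)=C(O)C(=C)C1=O
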